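**Plan**

- Numbering: lactone O1, C2 (C=O), C3 (CH–CH2OH), C4 (CH–OH), C5 (quaternary), side chain C1'–C15'. The cuts, in order, are C10'–C11' (B-alkyl Suzuki–Miyaura), O1–C5 (retro-Baeyer–Villiger, contracting the five-membered lactone ring to a cyclobutanone with a temporary C2–C5 bond), C5–C1' (radical addition to a 1-alkene), then C2–C3 and C4–C5 together (retro-[2+2]).
- Enabling feature: O1 sits between the carbonyl C2 and the fully substituted C5, and C4, which is 1,3 to C2, carries oxygen. Without O1 the ring carbons C2–C3–C4–C5 form a 3-alkoxycyclobutanone, the polarity-matched adduct of a ketene (C5=C2=O) and an (E)-enol ether (C3=C4–O).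
- Helpers: a chlorine on the ketene (it activates the ketene and holds the place of the chain, since a ketene cannot tell methyl from n-alkyl), the C2–C5 bond of the four-membered ring, a 1-arylethyl auxiliary on the C4 oxygen, and a silyl ether. They are removed in steps 5, 6 and 9.
- Forward order: enol ether (steps 1–3), cyclobutanone ring (step 4), chain stub on C5 (step 5), ring expansion to the γ-lactone (step 6), chain completion (steps 7 and 8), deprotection (step 9).
- Stereochemistry: C3/C4 trans comes from the E geometry of the enol ether, and the absolute sense from the (S)-auxiliary. C5 is set by radical C–C bond formation anti to the bulky C4 alkoxy group and is carried with retention through the 1,2-shift. The C11'=C12' (E) geometry comes from syn-hydrozirconation and stereoretentive coupling.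

Key step: step 4

Remarks: R* = (S)-1-(2,4,6-triisopropylphenyl)ethyl; TBS = tert-butyldimethylsilyl. Cyclobutanone numbering: C1 (C=O, later lactone C2), C2 (later C5), C3 (later C4), C4 (later C3).

Assumption: the facial sense of induction in step 4 is derived from the s-trans rotamer model given there. If the opposite sense were found, the equally available (R)-enantiomer of 1 would be used and nothing else would change. Compound 6 is used as the racemate, because its stereocentre is lost in 7.

**Step 1**
Reactants: 1 (S)-1-(2,4,6-triisopropylphenyl)ethanol; 2 methyl propiolate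
Product: 3 methyl (E)-3-(R*O)prop-2-enoate
Conditions: PMe3 (10 mol %), CH2Cl2, 0 °C to rt
Reagents that add atoms: none
Why: Phosphine-catalysed oxa-Michael addition of an alcohol to an alkynoate, which works with hindered alcohols, gives the E-β-alkoxyacrylate as the favoured geometry and does not touch the carbinol stereocentre.

**Step 2**
Reactants: 3 methyl (E)-3-(R*O)prop-2-enoate
Product: 4 (E)-3-(R*O)prop-2-en-1-ol
Conditions: i-Bu2AlH (2.2 equiv), CH2Cl2, −78 °C
Reagents that add atoms: none
Why: Ester-to-alcohol 1,2-reduction with a dialkylaluminium hydride at low temperature keeps the enol ether and its E geometry, and a non-acidic aqueous work-up protects the acid-labile 3-alkoxyallyl alcohol.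

**Step 3**
Reactants: 4 (E)-3-(R*O)prop-2-en-1-ol
Product: 5 (E)-1-(R*O)-3-(TBSO)prop-1-ene
Conditions: TBSCl, imidazole, CH2Cl2, 0 °C
Reagents that add atoms: tert-butyldimethylsilyl chloride, CC(C)(C)[Si](C)(C)Cl
Why: Standard silyl ether formation under basic conditions masks the primary alcohol, which would otherwise be acylated by 6 or 7 in step 4.

**Step 4**
Reactants: 5 (E)-1-(R*O)-3-(TBSO)prop-1-ene; 6 2-chloropropanoyl chloride
Product: 8 (2R,3S,4S)-2-chloro-2-methyl-3-(R*O)-4-(TBSOCH2)cyclobutan-1-one, via chloro(methyl)ketene 7 (not isolated)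
Conditions: 6 (3 equiv, added over 6 h), Et3N (4 equiv), hexane, 50 °C
Reagents that add atoms: none
Why: Et3N dehydrochlorinates 6 to chloro(methyl)ketene 7, and the nucleophilic β-carbon of enol ether 5 attacks the ketene carbonyl carbon while the ketene α-carbon closes onto the developing oxocarbenium carbon, so that C1–C4 and C2–C3 of the cyclobutanone (later C2–C3 and C4–C5 of the lactone) form in one concerted but asynchronous [2+2] cycloaddition. The closest known reaction type is the thermal haloketene–enol ether cycloaddition, which is established for enol ethers of this same hindered 1-arylethanol. The four-membered ring closes in the orthogonal [π2s + π2a] mode (alkene suprafacial, ketene antarafacial), and the non-polar solvent disfavours a long-lived zwitterion that could rotate. C3 and C4 come out trans because the E geometry of 5 is kept on the suprafacial partner, and their absolute configuration (3S,4S) is set by the auxiliary, whose aryl ring covers one face of the s-trans enol ether (carbinol C–H eclipsing the O–vinyl bond) so that 7 adds from the face of the carbinol methyl group. At C2 the small chlorine lies on the side of approach and ends trans to R*O, but this centre is planarised in step 5, so either epimer serves. The step needs regioselectivity, secured by the polarisation of the enol ether (3-alkoxy adduct only), and a cycloaddition faster than ketene self-condensation, secured by the activating chlorine and by slow generation of 7 in the presence of 5; a minor facial diastereomer can be removed by chromatography because the auxiliary is covalently bound.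

**Step 5**
Reactants: 8 (2R,3S,4S)-2-chloro-2-methyl-3-(R*O)-4-(TBSOCH2)cyclobutan-1-one; 9 deca-1,9-diene
Product: 10 (2R,3S,4S)-2-(dec-9-en-1-yl)-2-methyl-3-(R*O)-4-(TBSOCH2)cyclobutan-1-one
Conditions: 9 (15 equiv), (Me3Si)3SiH (1.3 equiv) and AIBN (0.2 equiv) added over 8 h, toluene, 80 °C
Reagents that add atoms: none
Why: In this Giese-type reductive radical addition the silyl radical abstracts chlorine, the planar electrophilic tertiary α-keto radical adds to a terminal carbon of the cheap diene held in large excess on the ring face anti to the bulky neighbouring R*O group (so both C2 epimers of 8 converge on the chain-trans-to-R*O product), and the slow hydrogen donor, kept dilute, quenches the secondary adduct radical.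

**Step 6**
Reactants: 10 (2R,3S,4S)-2-(dec-9-en-1-yl)-2-methyl-3-(R*O)-4-(TBSOCH2)cyclobutan-1-one
Product: 11 (3S,4S,5R)-5-(dec-9-en-1-yl)-5-methyl-4-(R*O)-3-(TBSOCH2)dihydrofuran-2(3H)-one
Conditions: 30% aq H2O2, AcOH, NaOAc, 0 °C to rt
Reagents that add atoms: hydrogen peroxide, OO
Why: In this strain-driven Baeyer–Villiger oxidation nucleophilic H2O2 adds to the four-ring ketone and leaves the unactivated terminal alkene alone, and the fully substituted C2 migrates in preference to C4 (tertiary and deactivated by its CH2O group) with retention, which makes lactone C5 (R).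

**Step 7**
Reactants: 12 pent-1-yne
Product: 14 (E)-1-iodopent-1-ene, via (E)-pent-1-enyl-Zr(Cl)Cp2 13 (not isolated)
Conditions: Cp2Zr(H)Cl, THF, rt; then I2, 0 °C
Reagents that add atoms: iodine, II
Why: Hydrozirconation is a syn, terminal-selective addition and iodinolysis of the C–Zr bond goes with retention, which gives the E-alkenyl iodide.

**Step 8**
Reactants: 11 (3S,4S,5R)-5-(dec-9-en-1-yl)-5-methyl-4-(R*O)-3-(TBSOCH2)dihydrofuran-2(3H)-one; 14 (E)-1-iodopent-1-ene
Product: 16 (3S,4S,5R)-5-methyl-5-[(E)-pentadec-11-en-1-yl]-4-(R*O)-3-(TBSOCH2)dihydrofuran-2(3H)-one, via B-alkyl-9-BBN adduct 15 (not isolated)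
Conditions: 9-BBN, THF, 0 °C to rt; then 14, PdCl2(dppf) (5 mol %), AsPh3, aq K3PO4, DMF, rt
Reagents that add atoms: none
Why: In this B-alkyl Suzuki–Miyaura coupling 9-BBN hydroborates the terminal alkene anti-Markovnikov much faster than it reduces a lactone, and the sp3–sp2 coupling keeps the geometry of the alkenyl iodide, which places the E double bond at C11'–C12'.

**Step 9**
Reactants: 16 (3S,4S,5R)-5-methyl-5-[(E)-pentadec-11-en-1-yl]-4-(R*O)-3-(TBSOCH2)dihydrofuran-2(3H)-one
Product: 17 (3S,4S,5R)-4-hydroxy-3-(hydroxymethyl)-5-methyl-5-[(E)-pentadec-11-en-1-yl]dihydrofuran-2(3H)-one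
Conditions: CF3CO2H, CH2Cl2, H2O, 0 °C, short exposure
Reagents that add atoms: none
Why: In this SN1-type acidolysis the hindered electron-rich benzylic ether ionises at the auxiliary carbon, so the C4–O bond and its configuration stay intact and the cation collapses to the styrene, the primary silyl ether is hydrolysed in the same medium, and the disubstituted alkene and the lactone (whose C5–O ionisation is retarded by the adjacent C4 oxygen) should survive.

**Compound list**

1 | (S)-1-(2,4,6-triisopropylphenyl)ethanol | C[C@H](O)c1c(C(C)C)cc(C(C)C)cc1C(C)C | starting material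
2 | methyl propiolate | C#CC(=O)OC | starting material
3 | methyl (E)-3-[(S)-1-(2,4,6-triisopropylphenyl)ethoxy]prop-2-enoate | C[C@H](O/C=C/C(=O)OC)c1c(C(C)C)cc(C(C)C)cc1C(C)C | intermediate
4 | (E)-3-[(S)-1-(2,4,6-triisopropylphenyl)ethoxy]prop-2-en-1-ol | C[C@H](O/C=C/CO)c1c(C(C)C)cc(C(C)C)cc1C(C)C | intermediate
5 | TBS ether of 4, (E)-enol ether | C[C@H](O/C=C/CO[Si](C)(C)C(C)(C)C)c1c(C(C)C)cc(C(C)C)cc1C(C)C | intermediate
6 | 2-chloropropanoyl chloride (racemic) | CC(Cl)C(=O)Cl | starting material
7 | chloro(methyl)ketene | CC(Cl)=C=O | intermediate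
8 | (2R,3S,4S)-2-chloro-2-methyl-3-(R*O)-4-(TBSOCH2)cyclobutan-1-one; CH3 cis, Cl trans and CH2OTBS trans to R*O | Cl[C@@]1(C)C(=O)[C@@H](CO[Si](C)(C)C(C)(C)C)[C@@H]1O[C@@H](C)c2c(C(C)C)cc(C(C)C)cc2C(C)C | intermediate
9 | deca-1,9-diene | C=CCCCCCCC=C | starting material
10 | (2R,3S,4S)-2-(dec-9-en-1-yl)-2-methyl-3-(R*O)-4-(TBSOCH2)cyclobutan-1-one; chain trans to R*O | C=CCCCCCCCC[C@@]1(C)C(=O)[C@@H](CO[Si](C)(C)C(C)(C)C)[C@@H]1O[C@@H](C)c2c(C(C)C)cc(C(C)C)cc2C(C)C | intermediate
11 | (3S,4S,5R)-5-(dec-9-en-1-yl)-5-methyl-4-(R*O)-3-(TBSOCH2)dihydrofuran-2(3H)-one | C=CCCCCCCCC[C@@]1(C)OC(=O)[C@@H](CO[Si](C)(C)C(C)(C)C)[C@@H]1O[C@@H](C)c2c(C(C)C)cc(C(C)C)cc2C(C)C | intermediate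
12 | pent-1-yne | CCCC#C | starting material
13 | (E)-pent-1-enyl-Zr(Cl)Cp2 (Cp rings drawn σ-bonded) | CCC/C=C/[Zr](Cl)(C1C=CC=C1)C1C=CC=C1 | intermediate
14 | (E)-1-iodopent-1-ene | CCC/C=C/I | intermediate
15 | B-alkyl-9-BBN adduct of 11 (boron on C10') | B1(CCCCCCCCCC[C@@]2(C)OC(=O)[C@@H](CO[Si](C)(C)C(C)(C)C)[C@@H]2O[C@@H](C)c3c(C(C)C)cc(C(C)C)cc3C(C)C)C4CCCC1CCC4 | intermediate
16 | (3S,4S,5R)-5-methyl-5-[(E)-pentadec-11-en-1-yl]-4-(R*O)-3-(TBSOCH2)dihydrofuran-2(3H)-one | CCC/C=C/CCCCCCCCCC[C@@]1(C)OC(=O)[C@@H](CO[Si](C)(C)C(C)(C)C)[C@@H]1O[C@@H](C)c2c(C(C)C)cc(C(C)C)cc2C(C)C | intermediate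
17 | (3S,4S,5R)-4-hydroxy-3-(hydroxymethyl)-5-methyl-5-[(E)-pentadec-11-en-1-yl]dihydrofuran-2(3H)-one | CCC/C=C/CCCCCCCCCC[C@@]1(C)OC(=O)[C@@H](CO)[C@@H]1O | target

Total step count: 9. Longest linear sequence: 8 (steps 1–6, 8, 9); step 7 is a side branch.

**Steps most likely to fail**

1. Step 4.
   - What may go wrong: self-condensation of 7 outruns its addition to the sluggish trans-disubstituted enol ether, and reaction through the s-cis rotamer of 5 erodes facial selectivity.
   - Fallback (sets out from 5, comes back at 8): the neutral ketene is given up for a cationic heterocumulene that cannot dimerise. 2-Chloro-N,N-dimethylpropanamide, (CF3SO2)2O and 2,6-di-tert-butyl-4-methylpyridine in CH2Cl2 at −20 °C give chloro(methyl)keteniminium triflate F1. Addition of 5 leads by a stepwise cationic [2+2] (enol ether carbon to iminium carbon, then enamine carbon to oxocarbenium carbon) to the cyclobutaniminium triflate F2. Hydrolysis with aqueous NaHCO3 gives 8.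

2. Step 5.
   - What may go wrong: hydrogen transfer to the stabilised tertiary radical before it adds, telomerisation of the adduct radical with the excess diene, or partial attack syn to R*O.
   - Fallback (sets out from 8, comes back at 10): bond formation is separated from hydrogen transfer by a Kharasch atom-transfer addition. Compound 8 and excess 9 with catalytic CuCl and tris(2-pyridylmethyl)amine at 60 °C give the 2-(2-chlorodec-9-enyl)cyclobutanone F3, because chlorine transfer from the copper chloride complex traps the adduct radical faster than it can add again. The unactivated secondary chloride is then reduced with (Me3Si)3SiH and AIBN in toluene at 80 °C to 10.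

3. Step 6.
   - What may go wrong: slow addition of H2O2 to the hindered carbonyl leaves time for loss of the silyl ether in the acidic medium, for heterolytic opening of the donor–acceptor cyclobutanone, or for epoxidation by peracetic acid formed in situ.
   - Fallback (sets out from 10, comes back at 11): oxygen is inserted photochemically instead of by a peroxide. Irradiation of 10 (λ > 300 nm, Pyrex) in aqueous THF causes α-cleavage on the more substituted side. The acyl–alkyl biradical recloses through oxygen to the ring-expanded oxacarbene with retention at the migrating carbon, and water traps it as the lactol F4. Ag2CO3 on Celite in refluxing toluene then oxidises F4 to 11.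

**Further compounds**

F1 | step 4 | chloro(methyl)keteniminium triflate, N-(2-chloroprop-1-en-1-ylidene)-N-methylmethanaminium trifluoromethanesulfonate | CC(Cl)=C=[N+](C)C.[O-]S(=O)(=O)C(F)(F)F
F2 | step 4 | cyclobutaniminium triflate, N,N-dimethyliminium analogue of 8 | Cl[C@@]1(C)C(=[N+](C)C)[C@@H](CO[Si](C)(C)C(C)(C)C)[C@@H]1O[C@@H](C)c2c(C(C)C)cc(C(C)C)cc2C(C)C.[O-]S(=O)(=O)C(F)(F)F
F3 | step 5 | (2R,3S,4S)-2-(2-chlorodec-9-en-1-yl)-2-methyl-3-(R*O)-4-(TBSOCH2)cyclobutan-1-one, epimers at the chloride carbon | C=CCCCCCCC(Cl)C[C@@]1(C)C(=O)[C@@H](CO[Si](C)(C)C(C)(C)C)[C@@H]1O[C@@H](C)c2c(C(C)C)cc(C(C)C)cc2C(C)C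
F4 | step 6 | lactol of 11, (3S,4S,5R)-5-(dec-9-en-1-yl)-5-methyl-4-(R*O)-3-(TBSOCH2)tetrahydrofuran-2-ol, anomers | C=CCCCCCCCC[C@@]1(C)OC(O)[C@@H](CO[Si](C)(C)C(C)(C)C)[C@@H]1O[C@@H](C)c2c(C(C)C)cc(C(C)C)cc2C(C)C
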